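**Retrosynthetic overview**
- Feature: C10 (quaternary, methyl-bearing) and C5 join ring A carbons C1–C4 to ring B. The C8 methyl and the 1,4-related C6/C9 positions of ring B match 2,6-dimethyl-1,4-benzoquinone, and C1–C4 with the C4 methyl is (E)-penta-1,3-diene.
- Ring B is bought as the quinone. Ring A is closed by an enantioselective oxazaborolidinium-catalysed Diels–Alder reaction that forms C1–C10 and C4–C5 and fixes C10. C5 is then epimerised to the trans fusion.
- The diene carries no donor at C3. Boron binds O6 and makes C10 the electrophilic carbon, so a 3-silyloxy group would send the CHMe terminus to C10. The C3 oxygen is therefore introduced later from the C2=C3 alkene and used to quaternise C4.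
- The C9 ketone is taken through the enol triflate to the C11 ester. C8=C9 epoxidation followed by SmI2 sets C8–OH and H9. The C6 and C3 oxygens are removed through tosylhydrazones.
- The C11 aldehyde is joined to a chiral-pool C12–C15 ylide that carries C13. Hydrogenation, angeloylation of C18–OH and fluoride deprotection finish the route.

Key step: step 1

Assumption (labdane numbering is used throughout): the (S)-catalyst is assigned from the usual pre-transition-state picture, with boron on O6 syn to C5–H and an aryl group covering one face. The equally available (R)-catalyst would be used, with nothing else changed, if the sense of induction proved opposite.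

**Step 1**
Reactants: 1 2,6-dimethyl-1,4-benzoquinone; 2 (E)-penta-1,3-diene
Product: 3 cis-fused endo adduct (4aS,5S,8aR)-2,5,8a-trimethyl-4a,5,8,8a-tetrahydronaphthalene-1,4-dione
Conditions: (S)-o-tolyl-CBS oxazaborolidine (20 mol%), Tf2NH (18 mol%), 2 (3 equiv), CH2Cl2, −78 → −40 °C
Reagents that add atoms: none
Why: The N-protonated oxazaborolidine binds the more basic and unhindered C6 oxygen (both ring methyls are β to it) syn to C5–H, which makes C10 the electrophilic end of C5=C10, and the diene adds in a concerted, asynchronous endo [4+2] in which its unsubstituted, more nucleophilic terminus C1 leads at C10 while C4 closes on C5. The closest known reactions are oxazaborolidinium triflimide-catalysed Diels–Alder additions of alkyl and 2-silyloxy dienes to methyl-substituted 1,4-benzoquinones, and the BF3-catalysed addition of piperylene to this same quinone, which is known to give this orientation. Ring A closes by the cycloaddition itself, a suprafacial six-electron closure that forms C1–C10 and C4–C5 together. C10 and C5 are set by the catalyst, whose aryl group leaves the C10-Re/C5-Si face open (the cis fusion follows from suprafacial addition), and C4 is set relative to them by the E geometry of the diene and the endo rule. Orientation, face and endo selectivity are needed but no site selectivity, since the two quinone C=C bonds are equivalent by symmetry. The orientation is secured because the C4 methyl of the diene and the boron on O6 polarise the two partners in the same sense.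

**Step 2**
Reactants: 3 cis-fused endo adduct
Product: 4 trans-fused ene-dione (4aR,5S,8aR)-2,5,8a-trimethyl-4a,5,8,8a-tetrahydronaphthalene-1,4-dione
Conditions: DBU (0.2 equiv), CH2Cl2, rt
Reagents that add atoms: none
Why: Base-catalysed epimerisation via the C5=C6 dienolate (aromatisation is blocked by quaternary C10) should convert the folded cis adduct, whose C4 methyl lies under ring B, into the more stable trans-fused ene-dione with H5 anti to the C10 methyl and the C4 methyl equatorial.

**Step 3**
Reactants: 4 trans-fused ene-dione
Product: 5 trans-fused saturated 6,9-dione with equatorial C8 methyl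
Conditions: Zn dust, AcOH, rt
Reagents that add atoms: none
Why: Zn/AcOH dissolving-metal reduction is specific for the C7=C8 bond held between two carbonyls and spares the isolated C2=C3 alkene; C8 stays epimerisable and should settle with its methyl equatorial, a centre that is erased again in step 6.

**Step 4**
Reactants: 5 saturated 6,9-dione
Product: 6 C6 mono-tosylhydrazone of 5 (C=N geometry immaterial)
Conditions: TsNHNH2 (1.05 equiv), MeOH, rt
Reagents that add atoms: p-toluenesulfonohydrazide, Cc1ccc(cc1)S(=O)(=O)NN
Why: Hydrazone condensation should choose the C6 carbonyl because C9 lies between quaternary C10 and the C8 methine, the 2,2,6-trisubstituted cyclohexanone situation that condenses only sluggishly.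

**Step 5**
Reactants: 6 C6 tosylhydrazone
Product: 7 C6-deoxy C9 ketone (trans-octalone keeping C2=C3)
Conditions: catecholborane (2 equiv), CHCl3, −10 °C; then NaOAc·3H2O, reflux
Reagents that add atoms: none
Why: Kabalka modification of the Caglioti tosylhydrazone reduction: hydride adds to C=N and acetate then releases sulfinate and N2 to leave CH2 at C6, under conditions that touch neither the hindered C9 ketone nor the alkene, after which C5 can no longer epimerise.

**Step 6**
Reactants: 7 C9 ketone
Product: 9 C8=C9 enol triflate, via potassium enolate 8 (not isolated)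
Conditions: KHMDS (1.2 equiv), THF, −78 → 0 °C; then PhNTf2, −78 °C → rt
Reagents that add atoms: N-phenylbis(trifluoromethanesulfonimide), O=S(=O)(N(c1ccccc1)S(=O)(=O)C(F)(F)F)C(F)(F)F
Why: Enolate O-triflation: with C10 quaternary only H8 can be removed, so the tetrasubstituted C8=C9 enolate forms regiospecifically and is trapped on oxygen, as is routine for 2,2,6-trimethylcyclohexanone.

**Step 7**
Reactants: 9 enol triflate
Product: 10 methyl C8=C9 enoate (C11 ester on C9)
Conditions: Pd(OAc)2 (5 mol%), dppf (6 mol%), CO (1 atm), MeOH, Et3N, DMF, 60 °C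
Reagents that add atoms: carbon monoxide, [C-]#[O+]; methanol, CO
Why: Palladium-catalysed methoxycarbonylation of a vinyl triflate (oxidative addition, CO insertion, methanolysis) brings in C11 at the crowded C9, where direct carbonyl addition would not be expected to work.

**Step 8**
Reactants: 10 enoate
Product: 11 2,3:8,9-bis-epoxide (both oxiranes on the H5 face)
Conditions: mCPBA (3 equiv), NaHCO3, CH2Cl2, 0 °C → reflux
Reagents that add atoms: 3-chloroperoxybenzoic acid, OOC(=O)c1cccc(Cl)c1
Why: Prilezhaev epoxidation of both alkenes: the peracid reaches each from the face opposite the axial C10 methyl, which places the C8–O bond and the C2/C3 oxirane on the H5 face, and the ester, twisted out of conjugation by its neighbours, leaves C8=C9 nucleophilic enough.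

**Step 9**
Reactants: 11 bis-epoxide
Product: 14 C1=C2 allylic C3 alcohol keeping the 8,9-epoxy ester, via hydroxy selenide 12 (not isolated), via selenoxide 13 (not isolated)
Conditions: (PhSe)2 (0.6 equiv), NaBH4 (1.3 equiv), EtOH, rt → 50 °C; then THF, 30% H2O2, 0 °C → rt
Reagents that add atoms: none
Why: Sharpless–Lauer sequence: the selenolate opens only the disubstituted oxirane, trans-diaxially at C2 (Fürst–Plattner rule) to leave an axial C3–OH, and the selenoxide eliminates syn and away from the carbinol carbon to give the C1=C2 allylic alcohol, while the fully substituted glycidic ester offers no site for SN2 attack.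

**Step 10**
Reactants: 14 allylic alcohol epoxy ester
Product: 15 C3,C8-diol ester (C8–OH equatorial, H9 axial)
Conditions: SmI2 (2.5 equiv), HMPA, Me2NCH2CH2OH, THF, 0 °C
Reagents that add atoms: none
Why: SmI2 reduction of an α,β-epoxy ester to a β-hydroxy ester: electron transfer to the ester cleaves only the C9–O bond so the C8–O configuration is kept, and the samarium enolate is protonated at C9 from the face away from the C8 and C10 methyls to give axial H9 and the equatorial ester, which is also the more stable epimer.

**Step 11**
Reactants: 15 diol ester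
Product: 16 C1=C2 C3 enone with free C8–OH
Conditions: Dess–Martin periodinane, NaHCO3, CH2Cl2, 0 °C → rt
Reagents that add atoms: none
Why: Dess–Martin oxidation takes the secondary allylic C3–OH to the enone and cannot touch the tertiary C8–OH.

**Step 12**
Reactants: 16 enone
Product: 17 C3 triethylsilyl dienol ether C8 triethylsilyl ether
Conditions: Et3SiOTf (3 equiv), Et3N (5 equiv), CH2Cl2, −78 → 0 °C
Reagents that add atoms: triethylsilyl trifluoromethanesulfonate, CC[Si](CC)(CC)OS(=O)(=O)C(F)(F)F
Why: Soft enolisation with a silyl triflate and an amine: H4 is the only enolisable hydrogen of the enone (C2 is vinylic and the gamma carbon C10 is quaternary), so the cross-conjugated C3 silyl dienol ether forms regiospecifically, and the same reagent caps the tertiary C8–OH.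

**Step 13**
Reactants: 17 silyl dienol ether
Product: 18 C4-quaternary enone (CH2OBn equatorial, methyl axial)
Conditions: BnOCH2Cl (1.5 equiv), ZnBr2 (15 mol%), CH2Cl2, −20 °C → rt
Reagents that add atoms: benzyl chloromethyl ether, ClCOCc1ccccc1
Why: Lewis-acid-promoted alkylation of a silyl enol ether with an α-chloro ether (Reetz-type SN1 alkylation, suited to fully substituted enol carbons): the oxocarbenium ion should enter C4 from the face opposite the axial C10 methyl, as in the classical alkylations of 4-methyl-3-oxo-trans-decalin enolates, making CH2OBn equatorial and the methyl axial.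

**Step 14**
Reactants: 18 C4-quaternary enone
Product: 19 C3 tosylhydrazone of 18 (C=N geometry immaterial)
Conditions: TsNHNH2 (1.2 equiv), THF–EtOH, 50 °C
Reagents that add atoms: p-toluenesulfonohydrazide, Cc1ccc(cc1)S(=O)(=O)NN
Why: Tosylhydrazone condensation at the only ketone present; the ester, benzyl ether and silyl ether are inert.

**Step 15**
Reactants: 19 enone tosylhydrazone
Product: 20 C3-deoxy ester with C2=C3 alkene
Conditions: catecholborane (2 equiv), CHCl3, −10 °C; then NaOAc·3H2O, reflux
Reagents that add atoms: none
Why: Kabalka reduction of an α,β-unsaturated tosylhydrazone: 1,2-hydride addition, loss of sulfinate and a retro-ene loss of N2 remove the C3 oxygen and move the alkene to C2=C3 without touching a stereocentre; the alkene is saturated in step 20.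

**Step 16**
Reactants: 20 ester
Product: 21 C11 aldehyde
Conditions: i-Bu2AlH (1.5 equiv), toluene, −78 °C; aq. potassium sodium tartrate
Reagents that add atoms: none
Why: Partial ester reduction with i-Bu2AlH: the aluminium hemiacetal of this crowded ester should persist at −78 °C and release the aldehyde only on work-up, with H9 staying axial.

**Step 17**
Reactants: 22 (R)-4-methyldihydrofuran-2(3H)-one
Product: 23 (R)-(3-carboxy-2-methylpropyl)triphenylphosphonium bromide
Conditions: Ph3P·HBr (1 equiv), neat, 170 °C
Reagents that add atoms: triphenylphosphine hydrobromide, [Br-].c1ccc(cc1)[PH+](c1ccccc1)c1ccccc1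
Why: Acid-assisted SN2 opening of the lactone at its O–CH2 carbon by PPh3, the known way from butyrolactone to (3-carboxypropyl)triphenylphosphonium bromide; the C13 stereocentre comes from the chiral pool and takes no part in the reaction.

**Step 18**
Reactants: 23 phosphonium acid
Product: 24 2-(trimethylsilyl)ethyl ester of 23
Conditions: Me3SiCH2CH2OH (1.5 equiv), EDC·HCl, DMAP (10 mol%), CH2Cl2, rt
Reagents that add atoms: 2-(trimethylsilyl)ethanol, C[Si](C)(C)CCO
Why: Steglich-type carbodiimide esterification gives an ester that survives base, hydrogenation and acylation and is cleaved by fluoride.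

**Step 19**
Reactants: 21 C11 aldehyde; 24 phosphonium ester
Product: 26 (11Z)-alkene carrying the full C11–C15 chain, via phosphorus ylide 25 (not isolated)
Conditions: 24 (1.5 equiv), NaHMDS (1.45 equiv), THF, −78 → 0 °C; then 21, −78 °C → rt
Reagents that add atoms: none
Why: Wittig olefination with a non-stabilised ylide forms C11=C12 (Z expected, irrelevant after step 20); deprotonation next to phosphorus is favoured over ester enolisation by acidity, and neither C9 nor C13 takes part in bond formation.

**Step 20**
Reactants: 26 diene
Product: 28 saturated C18 alcohol, via saturated benzyl ether 27 (not isolated)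
Conditions: H2 (1 atm), PtO2, EtOAc, rt; then Pd(OH)2/C, H2 (3 atm), EtOAc–EtOH
Reagents that add atoms: none
Why: Catalytic hydrogenation followed by hydrogenolysis: PtO2 saturates C2=C3 and C11=C12 with little alkene migration, which protects the allylic C13 centre, and Pd(OH)2/C then cleaves the benzyl ether, while the silyl ether and silylethyl ester are inert.

**Step 21**
Reactants: 28 C18 alcohol; 29 angelic acid
Product: 31 C18 angelate with C8 silyl ether and C15 silylethyl ester, via mixed anhydride 30 (not isolated)
Conditions: 29 (3 equiv), 2,4,6-Cl3C6H2COCl (3 equiv), Et3N, toluene, rt; then 28, 80 °C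
Reagents that add atoms: angelic acid (29), C/C=C(/C)C(=O)O
Why: Yamaguchi-type mixed-anhydride acylation without a nucleophilic catalyst, the established way to angelates without Z-to-E isomerisation; only the primary C18–OH is free.

**Step 22**
Reactants: 31 protected angelate
Product: 32 target CNP0315745.1
Conditions: Bu4NF (4 equiv), THF, 0 °C → rt; cold 0.1 M HCl work-up
Reagents that add atoms: none
Why: Fluoride-induced cleavage removes the silylethyl ester (β-elimination to ethene) and the triethylsilyl ether in one operation, under conditions that should neither hydrolyse nor isomerise the hindered neopentyl angelate.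

**Compound list**
1 | 2,6-dimethyl-1,4-benzoquinone | CC1=CC(=O)C=C(C)C1=O | starting material
2 | (E)-penta-1,3-diene | C=C/C=C/C | starting material
3 | cis-fused endo adduct (H4, H5 and C10 methyl on one face) | C[C@H]1C=CC[C@]2(C)[C@H]1C(=O)C=C(C)C2=O | intermediate
4 | trans-fused ene-dione | C[C@H]1C=CC[C@]2(C)[C@@H]1C(=O)C=C(C)C2=O | intermediate
5 | trans-fused saturated 6,9-dione, C8 methyl equatorial | C[C@H]1C=CC[C@]2(C)[C@@H]1C(=O)C[C@H](C)C2=O | intermediate
6 | C6 mono-tosylhydrazone | C[C@H]1C=CC[C@]2(C)[C@@H]1C(=NNS(=O)(=O)c1ccc(C)cc1)C[C@H](C)C2=O | intermediate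
7 | C6-deoxy C9 ketone | C[C@H]1C=CC[C@]2(C)[C@@H]1CC[C@H](C)C2=O | intermediate
8 | potassium C8=C9 enolate | C[C@H]1C=CC[C@]2(C)[C@@H]1CCC(C)=C2[O-].[K+] | intermediate
9 | C8=C9 enol triflate | C[C@H]1C=CC[C@]2(C)[C@@H]1CCC(C)=C2OS(=O)(=O)C(F)(F)F | intermediate
10 | methyl C8=C9 enoate | C[C@H]1C=CC[C@]2(C)[C@@H]1CCC(C)=C2C(=O)OC | intermediate
11 | 2,3:8,9-bis-epoxide | C[C@H]1[C@H]3O[C@H]3C[C@]2(C)[C@@H]1CC[C@]4(C)O[C@]24C(=O)OC | intermediate
12 | C2 axial phenylselenide, C3 axial alcohol | C[C@H]1[C@@H](O)[C@H]([Se]c3ccccc3)C[C@]2(C)[C@@H]1CC[C@]4(C)O[C@]24C(=O)OC | intermediate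
13 | selenoxide of 12 | C[C@H]1[C@@H](O)[C@H]([Se](=O)c3ccccc3)C[C@]2(C)[C@@H]1CC[C@]4(C)O[C@]24C(=O)OC | intermediate
14 | C1=C2 allylic C3 alcohol, 8,9-epoxy ester | C[C@H]1[C@@H](O)C=C[C@]2(C)[C@@H]1CC[C@]4(C)O[C@]24C(=O)OC | intermediate
15 | C3,C8-diol ester | C[C@H]1[C@@H](O)C=C[C@]2(C)[C@@H]1CC[C@](C)(O)[C@H]2C(=O)OC | intermediate
16 | C1=C2 C3 enone, C8 hydroxy ester | C[C@H]1C(=O)C=C[C@]2(C)[C@@H]1CC[C@](C)(O)[C@H]2C(=O)OC | intermediate
17 | C3 silyl dienol ether, C8 silyl ether | CC1=C(O[Si](CC)(CC)CC)C=C[C@]2(C)[C@@H]1CC[C@](C)(O[Si](CC)(CC)CC)[C@H]2C(=O)OC | intermediate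
18 | C4 benzyloxymethyl enone | c1ccccc1COC[C@@]1(C)C(=O)C=C[C@]2(C)[C@@H]1CC[C@](C)(O[Si](CC)(CC)CC)[C@H]2C(=O)OC | intermediate
19 | C3 tosylhydrazone of 18 | c1ccccc1COC[C@@]1(C)C(=NNS(=O)(=O)c3ccc(C)cc3)C=C[C@]2(C)[C@@H]1CC[C@](C)(O[Si](CC)(CC)CC)[C@H]2C(=O)OC | intermediate
20 | C3-deoxy ester with C2=C3 | c1ccccc1COC[C@@]1(C)C=CC[C@]2(C)[C@@H]1CC[C@](C)(O[Si](CC)(CC)CC)[C@H]2C(=O)OC | intermediate
21 | C11 aldehyde | c1ccccc1COC[C@@]1(C)C=CC[C@]2(C)[C@@H]1CC[C@](C)(O[Si](CC)(CC)CC)[C@H]2C=O | intermediate
22 | (R)-4-methyldihydrofuran-2(3H)-one | O1C[C@H](C)CC1=O | starting material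
23 | (R)-(3-carboxy-2-methylpropyl)triphenylphosphonium bromide | c1ccccc1[P+](c1ccccc1)(c1ccccc1)C[C@H](C)CC(=O)O.[Br-] | intermediate
24 | 2-(trimethylsilyl)ethyl ester of 23 | c1ccccc1[P+](c1ccccc1)(c1ccccc1)C[C@H](C)CC(=O)OCC[Si](C)(C)C.[Br-] | intermediate
25 | phosphorus ylide from 24 | c1ccccc1P(c1ccccc1)(c1ccccc1)=C[C@H](C)CC(=O)OCC[Si](C)(C)C | intermediate
26 | (11Z)-alkene, C2=C3 still present | c1ccccc1COC[C@@]1(C)C=CC[C@]2(C)[C@@H]1CC[C@](C)(O[Si](CC)(CC)CC)[C@H]2/C=C\[C@H](C)CC(=O)OCC[Si](C)(C)C | intermediate
27 | saturated benzyl ether | c1ccccc1COC[C@@]1(C)CCC[C@]2(C)[C@@H]1CC[C@](C)(O[Si](CC)(CC)CC)[C@H]2CC[C@H](C)CC(=O)OCC[Si](C)(C)C | intermediate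
28 | saturated C18 alcohol | OC[C@@]1(C)CCC[C@]2(C)[C@@H]1CC[C@](C)(O[Si](CC)(CC)CC)[C@H]2CC[C@H](C)CC(=O)OCC[Si](C)(C)C | intermediate
29 | angelic acid, (Z)-2-methylbut-2-enoic acid | C/C=C(/C)C(=O)O | starting material
30 | angelic 2,4,6-trichlorobenzoic anhydride | C/C=C(/C)C(=O)OC(=O)c1c(Cl)cc(Cl)cc1Cl | intermediate
31 | protected angelate | C/C=C(/C)C(=O)OC[C@@]1(C)CCC[C@]2(C)[C@@H]1CC[C@](C)(O[Si](CC)(CC)CC)[C@H]2CC[C@H](C)CC(=O)OCC[Si](C)(C)C | intermediate
32 | CNP0315745.1 | C/C=C(/C)C(=O)OC[C@@]1(C)CCC[C@]2(C)[C@@H]1CC[C@](C)(O)[C@H]2CC[C@H](C)CC(=O)O | target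

**Step count**
- Total step count: 22.
- Longest linear sequence: 20 (steps 1–16 and 19–22).

**Steps most likely to fail**

**Step 1.**
- Risk: the alkyl diene may add too slowly to the trisubstituted C5=C10 bond at the temperatures where the catalyst distinguishes the faces. Background addition and acid-induced oligomerisation of the diene would then erode enantiomeric purity and conversion.
- Fallback (racemic cycloaddition, then resolution), setting out from 1 and 2: BF3·OEt2 in CH2Cl2 at −20 °C gives 3 together with its mirror image ent-3 F1. Steps 2 and 3 as written then give 4 with ent-4 F2 and 5 with ent-5 F3. The racemic dione is ketalised only at the unhindered C6 carbonyl with (R,R)-hydrobenzoin (PPTS, benzene, water separator). This gives the diastereomers hydrobenzoin C6 ketal of 5 F4 and hydrobenzoin C6 ketal of ent-5 F5, which are separated by crystallisation or chromatography. Treatment of F4 with 1 M HCl in THF returns enantiopure 5, where the route is rejoined.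

**Step 13.**
- Risk: bond formation at the fully substituted C4 may be slower than protodesilylation back to the enone, or the facial preference may erode with the small cationic electrophile.
- Fallback (carbonyl addition instead of alkylation), setting out from 17: a Mukaiyama aldol reaction with 37% aqueous formaldehyde and Yb(OTf)3 (10 mol%) in THF–H2O gives the C4 hydroxymethyl enone F6. This is benzylated under neutral conditions with 2-benzyloxy-1-methylpyridinium triflate and MgO in PhCF3 at 85 °C, which avoids retro-aldol loss of formaldehyde. The route is rejoined at 18.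

**Step 19.**
- Risk: the aldehyde sits between two quaternary carbons. The basic, β-branched ylide may deprotonate C9, with β-elimination of the C8 silyloxy group, faster than it adds.
- Fallback (chain built in pieces with small, weakly basic reagents, C13 set by a catalyst), setting out from 21:
  - Masamune–Roush Horner–Wadsworth–Emmons reaction with diethyl (2-oxopropyl)phosphonate, LiCl and DBU in MeCN gives the (11E)-enone F7.
  - H2 over Pd/C with pyridine in EtOAc saturates both alkenes but keeps the benzyl ether and gives the saturated methyl ketone F8.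
  - A second Horner–Wadsworth–Emmons reaction with 2-(trimethylsilyl)ethyl (diethoxyphosphoryl)acetate and NaH in THF gives, after removal of the Z isomer, the (13E)-enoate F9.
  - Copper hydride conjugate reduction (Cu(OAc)2·H2O, the DTBM-SEGPHOS antipode matched to the 13S centre, PMHS, t-BuOH, toluene) gives 27. The second stage of step 20 then continues to 28.

**Further compounds**
F1 | step 1 | ent-3 | C[C@@H]1C=CC[C@@]2(C)[C@@H]1C(=O)C=C(C)C2=O
F2 | step 1 | ent-4 | C[C@@H]1C=CC[C@@]2(C)[C@H]1C(=O)C=C(C)C2=O
F3 | step 1 | ent-5 | C[C@@H]1C=CC[C@@]2(C)[C@H]1C(=O)C[C@@H](C)C2=O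
F4 | step 1 | (R,R)-hydrobenzoin C6 ketal of 5 | C[C@H]1C=CC[C@]2(C)[C@@H]1C3(O[C@H](c4ccccc4)[C@@H](c4ccccc4)O3)C[C@H](C)C2=O
F5 | step 1 | (R,R)-hydrobenzoin C6 ketal of ent-5 | C[C@@H]1C=CC[C@@]2(C)[C@H]1C3(O[C@H](c4ccccc4)[C@@H](c4ccccc4)O3)C[C@@H](C)C2=O
F6 | step 13 | C4 hydroxymethyl enone | OC[C@@]1(C)C(=O)C=C[C@]2(C)[C@@H]1CC[C@](C)(O[Si](CC)(CC)CC)[C@H]2C(=O)OC
F7 | step 19 | (11E)-enone | c1ccccc1COC[C@@]1(C)C=CC[C@]2(C)[C@@H]1CC[C@](C)(O[Si](CC)(CC)CC)[C@H]2/C=C/C(C)=O
F8 | step 19 | saturated methyl ketone | c1ccccc1COC[C@@]1(C)CCC[C@]2(C)[C@@H]1CC[C@](C)(O[Si](CC)(CC)CC)[C@H]2CCC(C)=O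
F9 | step 19 | (13E)-enoate | c1ccccc1COC[C@@]1(C)CCC[C@]2(C)[C@@H]1CC[C@](C)(O[Si](CC)(CC)CC)[C@H]2CC/C(C)=C/C(=O)OCC[Si](C)(C)C
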